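The data were computed with constants of no real substance.

In a stirred flask of constant volume I follow one molecule of starting material. It becomes intermediate and reaches a fork: partner captures it, or a second intermediate couples with it to homo product. Once captured it stands as target, and a second partner can turn that into over-reaction product.

| setting | gamma | beta | eta | zeta | Sunday's | Monday's | Saturday's | Thursday's |
|---|---|---|---|---|---|---|---|---|
| starting material | 0.050 M | 0.025 M | 0.038 M | 0.050 M | 0.050 M | 0.050 M (fed, over 30 s) | 0.050 M | 0.050 M |
| partner | 0.055 M | 0.055 M | 0.055 M | 0.028 M | 0.0550 M (fed, over 30 s) | 0.0550 M | 0.0550 M | 0.0550 M (fed, over 8.0 s) |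
| remark | run made earlier | run made earlier | run made earlier | run made earlier | all else is in the flask from the start; the feed brings no volume worth counting | all else is in the flask from the start; the feed brings no volume worth counting | everything together at the start | all else is in the flask from the start; the feed brings no volume worth counting |
| time |  |  |  |  | 2.5 min | 2.5 min | 2.5 min | 2.5 min |

| run | time / s | over-reaction product / % | target / % |
|---|---|---|---|
| gamma | 10.0 | 10.8 | 57.5 |
| gamma | 15.0 | 13.4 | 55.3 |
| gamma | 25.0 | 19.1 | 49.8 |
| gamma | 40.0 | 26.8 | 41.3 |
| gamma | 50.0 | 30.4 | 38.2 |
| gamma | 80.0 | 36.6 | 30.8 |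
| gamma | 90.0 | 36.4 | 30.1 |
| beta | 15.0 | 29.2 | 51.2 |
| beta | 30.0 | 45.9 | 33.9 |
| beta | 50.0 | 59.7 | 20.1 |
| beta | 60.0 | 63.2 | 15.5 |
| beta | 80.0 | 69.9 | 9.9 |
| beta | 90.0 | 70.3 | 9.4 |
| beta | 120 | 75.5 | 5.5 |
| eta | 10.0 | 14.8 | 59.0 |
| eta | 15.0 | 19.7 | 52.2 |
| eta | 20.0 | 23.8 | 46.1 |
| eta | 30.0 | 33.6 | 39.0 |
| eta | 50.0 | 42.1 | 31.3 |
| eta | 80.0 | 49.3 | 22.8 |
| eta | 120 | 57.1 | 15.9 |
| zeta | 25.0 | 6.8 | 37.2 |
| zeta | 50.0 | 9.4 | 34.1 |
| zeta | 80.0 | 12.1 | 30.0 |
| zeta | 90.0 | 10.7 | 32.0 |
| zeta | 120 | 12.1 | 27.4 |

(readings scatter by 1 percentage point)

- percent here means starting material units held: one homo product or idle adduct counts as two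
- what is said of target includes idle adduct and crystals
- crystals is a solid; its amount is given per volume of the solution
- candidate steps: starting material -> intermediate; partner + intermediate -> target; 2 intermediate -> homo product; partner + target -> over-reaction product; starting material + target <-> idle adduct; crystals <-> target
- in an amount of target, one idle adduct counts as one target

* the flask that comes out highest in amount of over-reaction product, in percent of the starting material charged; "all alike" if 1.5 percentage points covers them all (Sunday's / Monday's / Saturday's / Thursday's / all alike)
* amount of over-reaction product at the end, in percent of the starting material charged, Sunday's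
* amount of over-reaction product at the end, in percent of the starting material charged, Monday's
* amount of over-reaction product at the end, in percent of the starting material charged, Saturday's
* amount of over-reaction product at the end, in percent of the starting material charged, Thursday's

Target plus over-reaction product therefore counts every molecule captured. In the gamma run, which has Saturday's charges, this capture share reads 68.3% at 10.0 s and averages 67.0% over the last two readings. Each captured molecule costs one partner and each over-reaction product one more, so I reckon:

ceiling = 110% − 67.0% = 43.0%

This over-reaction ceiling, the partner charge over the starting material charge less the capture share, is the level I expect for Saturday's curve, since the capture share is larger, which makes partner the limiting reagent of the over-reaction.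

The gamma readings climb 16 percentage points between 10.0 s and 40.0 s. Continued straight, that line meets the ceiling at 70.5 s, but the curve bends first, reading 36.6% at 80.0 s. The distance below the ceiling shrinks from 16 points at 40.0 s to 6.6 points at 90.0 s. Read as an exponential decay, that gives a time constant of 56.0 s, so my estimate for Saturday's at 2.5 min is:

over-reaction product = 43.0% − 6.6 points × exp(−(150 s − 90.0 s) / 56.0 s) = 40.8%

For Monday's, the starting material is fed over 30 s, so as my own estimate I take the capture share of the beta run, the lowest starting material charge shown. That gives a ceiling of 29.6%.

The forecast names Saturday's highest and gives Sunday's 12.5%, Monday's 20%, Saturday's 39.5% and Thursday's 21%. For Monday's it holds that “over-reaction during the feed uses up partner”, and there my figure differs from it.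

Saturday's comes out highest at 40.5%, 2.5 points below the ceiling of 43.0%, with Sunday's at 10.1% and Thursday's at 23.7%. Monday's gives 30.0%, not the forecast's 20%, and holds 49.3% of target at the end, crystals counted in.

    starting material → intermediate (k = 1.06 s⁻¹)
    partner + intermediate → target (k = 36.9 M⁻¹ s⁻¹)
    2 intermediate → homo product (k = 63.6 M⁻¹ s⁻¹)
    partner + target → over-reaction product (k = 1.13 M⁻¹ s⁻¹)
    starting material + target ⇌ idle adduct, settled at all times (K = 54.6 M⁻¹)
    crystals ⇌ target, rate k6*(cs6 - [target]) while solid is left; crystals form when [target] > cs6 (solubility = 19.0 mM, k = 0.626 s⁻¹)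

Monday's own capture share at 2.5 min makes its ceiling 30.7%, and at 25.0 min its over-reaction product stands at 30.7%. In the neighbour of Saturday's charged with 0.12 M of starting material, the same subtraction gives 5.02%, and the over-reaction product of that flask ends at 4.88%.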